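**Retrosynthetic overview**

1. Target 15 comes from TIPS ether 14 by desilylation; 14 from diester 13 by one DIBAL-H reduction of both esters; 13 from bromo ester 11 by a Heck reaction with methyl acrylate 12. The C3 ester is the CH2OH group at a higher oxidation level.
2. Key disconnection: the bond from the syringyl ring carbon to C2 of the dihydrofuran, made by an enantioselective Rh(I)/chiral-diene dearomative 1,4-arylation of the flat, achiral benzofuran ester 4 with arylboronic acid 9. The same operation sets C2 and, after epimerisation in the flask, the trans C3.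
3. Enabling feature: in 4 the furan-ring atoms O1–C2=C3 together with the ester on C3 form a vinylogous carbonate. C2 is therefore the β-carbon of an enoate inside a weakly aromatic five-membered ring, and the C3 enolate is conjugated with the benzene ring.
4. Ring order: both benzene rings are bought. The furan ring is made first as an aromatic benzofuran (step 1, from salicylaldehyde 1 and diazo ester 2) and is reduced to the dihydrofuran in the key step; no ring is formed afterwards.
5. Boronic acid 9 comes from 4-bromo-2,6-dimethoxyphenol 5 by silylation and lithiation–borylation.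

Key step: step 4

Remark: the sense of induction of the chiral diene in step 4 is not assigned here; the ligand antipode that delivers the aryl group to the Re face of C2 (O1 > C3 > H) is meant, and both antipodes are accessible.

**Route**

Step 1
Reactants: 1 5-bromo-2-hydroxy-3-methoxybenzaldehyde; 2 ethyl diazoacetate
Product: 4 ethyl 5-bromo-7-methoxy-1-benzofuran-3-carboxylate, via lactol 3 (not isolated)
Conditions: HBF4·OEt2 (10 mol %), CH2Cl2, 23 °C (slow addition of 2); then conc. H2SO4, 23 °C
Reagents that add atoms: none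
Why: Brønsted-acid-catalysed addition of the diazo ester to the aldehyde and 1,2-aryl shift with loss of N2 (Roskamp-type homologation) give the α-formyl arylacetate, which closes to lactol 3 and is dehydrated by H2SO4 to the aromatic benzofuran-3-carboxylate, a sequence with close precedent on substituted salicylaldehydes; no stereocentre is formed.

Step 2
Reactants: 5 4-bromo-2,6-dimethoxyphenol
Product: 6 (4-bromo-2,6-dimethoxyphenoxy)tri(propan-2-yl)silane
Conditions: TIPSCl (1.3 equiv), imidazole (2.5 equiv), DMF, 50 °C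
Reagents that add atoms: triisopropylsilyl chloride (TIPSCl), CC(C)[Si](Cl)(C(C)C)C(C)C
Why: Imidazole-promoted silyl ether formation at the phenol; TIPS is chosen because it should withstand organolithium, aqueous base, Pd and DIBAL-H and is removed by fluoride without touching the alkene, the allylic alcohol or the benzylic ether of the target.

Step 3
Reactants: 6 (4-bromo-2,6-dimethoxyphenoxy)tri(propan-2-yl)silane
Product: 9 [3,5-dimethoxy-4-(triisopropylsilyloxy)phenyl]boronic acid, via aryllithium 7 (not isolated), via lithium borate 8 (not isolated)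
Conditions: n-BuLi (1.1 equiv), THF, −78 °C; B(OiPr)3 (1.5 equiv), −78 to 23 °C; 1 M HCl, 0 °C (brief)
Reagents that add atoms: triisopropyl borate, CC(C)OB(OC(C)C)OC(C)C; water, O
Why: Bromine–lithium exchange is faster than ortho-lithiation next to OMe, and trapping of aryllithium 7 with the borate followed by mild hydrolysis of ate complex 8 is the standard lithiation–borylation route to arylboronic acids.

Step 4
Reactants: 4 ethyl 5-bromo-7-methoxy-1-benzofuran-3-carboxylate; 9 [3,5-dimethoxy-4-(triisopropylsilyloxy)phenyl]boronic acid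
Product: 11 ethyl (2S,3S)-5-bromo-2-[3,5-dimethoxy-4-(triisopropylsilyloxy)phenyl]-7-methoxy-2,3-dihydro-1-benzofuran-3-carboxylate (trans), via cis ester 10 (not isolated)
Conditions: [RhCl(C2H4)2]2 (3 mol %), chiral diene Ph-bod* (6.6 mol %), 9 (2.5 equiv), K3PO4 (0.5 equiv), dioxane/H2O 10:1, 70 °C; then DBU (0.3 equiv), 23 °C
Reagents that add atoms: none
Why: Proposed new method: transmetalation from 9 gives an aryl–Rh(I)(diene) species that should insert the C2=C3 bond of 4 with the aryl group going to C2, the β-carbon of the vinylogous carbonate O1–C2=C3–CO2Et, to give an aryl-conjugated oxa-π-allyl rhodium enolate that water protonates, which regenerates Rh–OH (Hayashi–Miyaura cycle). The closest known reaction types are the Rh(I)-catalysed asymmetric 1,4-arylation (chiral diene or bisphosphine ligands) of chromones, coumarins and α,β-unsaturated esters and the dearomative conjugate addition of radicals and soft nucleophiles to benzofurans that carry an acceptor at C3. No ring is closed: the pre-formed furan ring is only reduced to the dihydrofuran, and the small resonance energy of that ring is repaid by the new C–C bond and the stabilised enolate. C2 is set by the chiral diene, which leaves the Re face of C2 open to the migrating aryl group, and C3 by substrate control, because the kinetically protonated cis ester 10 epimerises through its enolate (K3PO4, then DBU) to the more stable trans ester 11. The step needs C2 regioselectivity and 1,4- over 1,2-addition (both secured by the C3 ester, and C2 is also the normal site of aryl–metal insertion into benzofurans), tolerance of the aryl bromide (Rh(I)/diene should not add oxidatively to Ar–Br under these conditions) and an intact C2–O1 bond, which is secured because ring opening of the ester enolate would be a retro-5-endo-trig elimination and the quinone-methide pathway is closed by the TIPS ether.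

Step 5
Reactants: 11 ethyl (2S,3S)-5-bromo-2-[3,5-dimethoxy-4-(triisopropylsilyloxy)phenyl]-7-methoxy-2,3-dihydro-1-benzofuran-3-carboxylate; 12 methyl acrylate
Product: 13 ethyl (2S,3S)-2-[3,5-dimethoxy-4-(triisopropylsilyloxy)phenyl]-7-methoxy-5-[(E)-3-methoxy-3-oxoprop-1-en-1-yl]-2,3-dihydro-1-benzofuran-3-carboxylate
Conditions: Pd(P(t-Bu)3)2 (3 mol %), Cy2NMe (1.2 equiv), dioxane, 23–50 °C
Reagents that add atoms: none
Why: Mizoroki–Heck reaction in which the Pd/P(t-Bu)3 catalyst should insert into the electron-rich aryl bromide near room temperature and syn-insertion/syn-β-hydride elimination gives the (E)-cinnamate, while the hindered amine cannot touch C2 (no acidic H) and could at most return C3 to the favoured trans arrangement.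

Step 6
Reactants: 13 ethyl (2S,3S)-2-[3,5-dimethoxy-4-(triisopropylsilyloxy)phenyl]-7-methoxy-5-[(E)-3-methoxy-3-oxoprop-1-en-1-yl]-2,3-dihydro-1-benzofuran-3-carboxylate
Product: 14 (E)-3-[(2S,3R)-2-[3,5-dimethoxy-4-(triisopropylsilyloxy)phenyl]-3-(hydroxymethyl)-7-methoxy-2,3-dihydro-1-benzofuran-5-yl]prop-2-en-1-ol
Conditions: DIBAL-H (6 equiv), CH2Cl2, −78 to −20 °C; aq. Rochelle salt
Reagents that add atoms: none
Why: DIBAL-H ester reduction that should convert the saturated ester and, by 1,2-reduction, the cinnamate into the two primary alcohols in one operation at low temperature, where the silyl ether, the alkene geometry and both stereocentres are untouched (the descriptor at C3 changes to R only through the CIP priorities).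

Step 7
Reactants: 14 (E)-3-[(2S,3R)-2-[3,5-dimethoxy-4-(triisopropylsilyloxy)phenyl]-3-(hydroxymethyl)-7-methoxy-2,3-dihydro-1-benzofuran-5-yl]prop-2-en-1-ol
Product: 15 4-[(2S,3R)-3-(hydroxymethyl)-5-[(E)-3-hydroxyprop-1-en-1-yl]-7-methoxy-2,3-dihydro-1-benzofuran-2-yl]-2,6-dimethoxyphenol (CNP0191372.1)
Conditions: TBAF (1.2 equiv), AcOH (1.2 equiv), THF, 0 °C
Reagents that add atoms: none
Why: Fluoride-mediated cleavage of the aryl silyl ether, buffered with acetic acid so that the phenoxide is protonated at once and cannot open the benzylic C2–O bond through a p-quinone methide; no stereocentre is touched.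

**Compound list**

1 | 5-bromo-2-hydroxy-3-methoxybenzaldehyde | COc1cc(Br)cc(C=O)c1O | starting material
2 | ethyl diazoacetate | CCOC(=O)C=[N+]=[N-] | starting material
3 | ethyl 5-bromo-2-hydroxy-7-methoxy-2,3-dihydro-1-benzofuran-3-carboxylate (lactol, mixture of stereoisomers) | CCOC(=O)C1C(O)Oc2c(OC)cc(Br)cc21 | intermediate
4 | ethyl 5-bromo-7-methoxy-1-benzofuran-3-carboxylate | CCOC(=O)c1coc2c(OC)cc(Br)cc12 | intermediate
5 | 4-bromo-2,6-dimethoxyphenol | COc1cc(Br)cc(OC)c1O | starting material
6 | (4-bromo-2,6-dimethoxyphenoxy)tri(propan-2-yl)silane | COc1cc(Br)cc(OC)c1O[Si](C(C)C)(C(C)C)C(C)C | intermediate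
7 | [3,5-dimethoxy-4-(triisopropylsilyloxy)phenyl]lithium | COc1cc([Li])cc(OC)c1O[Si](C(C)C)(C(C)C)C(C)C | intermediate
8 | lithium [3,5-dimethoxy-4-(triisopropylsilyloxy)phenyl]tri(propan-2-yloxy)borate | [Li+].COc1cc([B-](OC(C)C)(OC(C)C)OC(C)C)cc(OC)c1O[Si](C(C)C)(C(C)C)C(C)C | intermediate
9 | [3,5-dimethoxy-4-(triisopropylsilyloxy)phenyl]boronic acid | COc1cc(B(O)O)cc(OC)c1O[Si](C(C)C)(C(C)C)C(C)C | intermediate
10 | ethyl (2S,3R)-5-bromo-2-[3,5-dimethoxy-4-(triisopropylsilyloxy)phenyl]-7-methoxy-2,3-dihydro-1-benzofuran-3-carboxylate (cis) | COc1cc([C@H]2Oc3c(OC)cc(Br)cc3[C@H]2C(=O)OCC)cc(OC)c1O[Si](C(C)C)(C(C)C)C(C)C | intermediate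
11 | ethyl (2S,3S)-5-bromo-2-[3,5-dimethoxy-4-(triisopropylsilyloxy)phenyl]-7-methoxy-2,3-dihydro-1-benzofuran-3-carboxylate (trans) | COc1cc([C@H]2Oc3c(OC)cc(Br)cc3[C@@H]2C(=O)OCC)cc(OC)c1O[Si](C(C)C)(C(C)C)C(C)C | intermediate
12 | methyl acrylate | C=CC(=O)OC | starting material
13 | ethyl (2S,3S)-2-[3,5-dimethoxy-4-(triisopropylsilyloxy)phenyl]-7-methoxy-5-[(E)-3-methoxy-3-oxoprop-1-en-1-yl]-2,3-dihydro-1-benzofuran-3-carboxylate | COc1cc([C@H]2Oc3c(OC)cc(/C=C/C(=O)OC)cc3[C@@H]2C(=O)OCC)cc(OC)c1O[Si](C(C)C)(C(C)C)C(C)C | intermediate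
14 | (E)-3-[(2S,3R)-2-[3,5-dimethoxy-4-(triisopropylsilyloxy)phenyl]-3-(hydroxymethyl)-7-methoxy-2,3-dihydro-1-benzofuran-5-yl]prop-2-en-1-ol | COc1cc([C@H]2Oc3c(OC)cc(/C=C/CO)cc3[C@@H]2CO)cc(OC)c1O[Si](C(C)C)(C(C)C)C(C)C | intermediate
15 | 4-[(2S,3R)-3-(hydroxymethyl)-5-[(E)-3-hydroxyprop-1-en-1-yl]-7-methoxy-2,3-dihydro-1-benzofuran-2-yl]-2,6-dimethoxyphenol | COc1cc([C@H]2Oc3c(OC)cc(/C=C/CO)cc3[C@@H]2CO)cc(OC)c1O | target

**Step count and risks**

Total steps: 7. Longest linear sequence: 6 steps (5 → 6 → 9 → 11 → 13 → 14 → 15; steps 2–7).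

Steps most likely to fail:

1. Step 4 (Proposed new method). Insertion of the aryl–rhodium species into the aromatic, trisubstituted enoate may be slower than protodeboronation of the electron-rich boronic acid, or the facial discrimination at C2 may be poor. The fallback uses known chemistry, sets out from 9 and comes back at 11: the same bond is made on a chromone, and the six-membered ring is contracted afterwards. Commercial 1-(2-hydroxy-3-methoxyphenyl)ethanone is brominated para to the hydroxyl group (NBS, MeCN, 0 °C) to 1-(5-bromo-2-hydroxy-3-methoxyphenyl)ethanone F1. Condensation with DMF-DMA (toluene, 100 °C) gives (E)-1-(5-bromo-2-hydroxy-3-methoxyphenyl)-3-(dimethylamino)prop-2-en-1-one F2, and HCl (CH2Cl2, 23 °C) closes it to 6-bromo-8-methoxy-4H-chromen-4-one F3. Pd(II)/pyridine-oxazoline-catalysed asymmetric conjugate addition of 9 (Pd(OCOCF3)2, t-BuPyOx antipode for the 2S product, NH4PF6, H2O, ClCH2CH2Cl, 60 °C) should give (2S)-6-bromo-2-[3,5-dimethoxy-4-(triisopropylsilyloxy)phenyl]-8-methoxy-2,3-dihydro-4H-chromen-4-one F4. Oxidative ring contraction of this flavanone with PhI(OAc)2 and H2SO4 in triethyl orthoformate (23 °C) should then return trans ester 11: the arene carbon shifts from C4 to C3 anti to the departing iodane, C2 keeps its configuration, and the former C4 becomes the ethyl ester.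

2. Step 5. Oxidative addition into the electron-rich aryl bromide may be slow, and prolonged heating with amine base may erode the configuration at C3 by enolisation of the α-aryl ester. The fallback sets out from 11 and comes back at 15, bringing in the side chain at the alcohol oxidation level. Suzuki–Miyaura coupling of 11 with commercial (E)-3-(tert-butyldimethylsilyloxy)prop-1-en-1-ylboronic acid pinacol ester (Pd(dppf)Cl2, K3PO4, THF/H2O, 50 °C) should give ethyl (2S,3S)-5-[(E)-3-(tert-butyldimethylsilyloxy)prop-1-en-1-yl]-2-[3,5-dimethoxy-4-(triisopropylsilyloxy)phenyl]-7-methoxy-2,3-dihydro-1-benzofuran-3-carboxylate F5. LiBH4 reduction of the single ester (THF, 0 °C) gives [(2S,3R)-5-[(E)-3-(tert-butyldimethylsilyloxy)prop-1-en-1-yl]-2-[3,5-dimethoxy-4-(triisopropylsilyloxy)phenyl]-7-methoxy-2,3-dihydro-1-benzofuran-3-yl]methanol F6. TBAF/AcOH (THF, 0 °C) removes both silyl groups and gives 15.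

3. Step 3. The aryllithium may be butylated by the 1-bromobutane formed in the exchange, and the electron-rich boronic acid may protodeboronate or lose the silyl group during acidic hydrolysis of the borate. The fallback sets out from 6 and comes back at 9 without an organolithium. Miyaura borylation of 6 (B2pin2, Pd(dppf)Cl2, KOAc, dioxane, 85 °C) should give 2-[3,5-dimethoxy-4-(triisopropylsilyloxy)phenyl]-4,4,5,5-tetramethyl-1,3,2-dioxaborolane F7. Oxidative cleavage of the pinacol ester (NaIO4, NH4OAc, acetone/H2O, 23 °C) then gives boronic acid 9 under near-neutral conditions.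

**Further compounds**

F1 | step 4 | 1-(5-bromo-2-hydroxy-3-methoxyphenyl)ethanone | CC(=O)c1cc(Br)cc(OC)c1O
F2 | step 4 | (E)-1-(5-bromo-2-hydroxy-3-methoxyphenyl)-3-(dimethylamino)prop-2-en-1-one | CN(C)/C=C/C(=O)c1cc(Br)cc(OC)c1O
F3 | step 4 | 6-bromo-8-methoxy-4H-chromen-4-one | COc1cc(Br)cc2c(=O)ccoc12
F4 | step 4 | (2S)-6-bromo-2-[3,5-dimethoxy-4-(triisopropylsilyloxy)phenyl]-8-methoxy-2,3-dihydro-4H-chromen-4-one | COc1cc([C@@H]2CC(=O)c3cc(Br)cc(OC)c3O2)cc(OC)c1O[Si](C(C)C)(C(C)C)C(C)C
F5 | step 5 | ethyl (2S,3S)-5-[(E)-3-(tert-butyldimethylsilyloxy)prop-1-en-1-yl]-2-[3,5-dimethoxy-4-(triisopropylsilyloxy)phenyl]-7-methoxy-2,3-dihydro-1-benzofuran-3-carboxylate | COc1cc([C@H]2Oc3c(OC)cc(/C=C/CO[Si](C)(C)C(C)(C)C)cc3[C@@H]2C(=O)OCC)cc(OC)c1O[Si](C(C)C)(C(C)C)C(C)C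
F6 | step 5 | [(2S,3R)-5-[(E)-3-(tert-butyldimethylsilyloxy)prop-1-en-1-yl]-2-[3,5-dimethoxy-4-(triisopropylsilyloxy)phenyl]-7-methoxy-2,3-dihydro-1-benzofuran-3-yl]methanol | COc1cc([C@H]2Oc3c(OC)cc(/C=C/CO[Si](C)(C)C(C)(C)C)cc3[C@@H]2CO)cc(OC)c1O[Si](C(C)C)(C(C)C)C(C)C
F7 | step 3 | 2-[3,5-dimethoxy-4-(triisopropylsilyloxy)phenyl]-4,4,5,5-tetramethyl-1,3,2-dioxaborolane | COc1cc(B2OC(C)(C)C(C)(C)O2)cc(OC)c1O[Si](C(C)C)(C(C)C)C(C)C
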